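Carbons are numbered along the chain from the butenyl methyl (C1) to the ring CHMe (C20). The route rests on the lactone ring C15–C16–O–C17–C18 of the oxabicyclo[2.2.1]heptane: without its oxygen it is the cyclobutanone C15–C16–C17–C18 of a bicyclo[2.1.1]hexan-5-one, the crossed [2+2] adduct of a ketene (C17=C18) and a Z-trisubstituted alkene (C15=C16) tethered through C19–C20. One operation closes cyclobutanone and cyclopentane, forms C16–C17 and C15–C18, and sets C15, C16 and C18 from C20. Its precursor is an acyclic acid chloride with a C19 dioxolane and a Z-allylic silyl ether. Baeyer–Villiger oxidation, polyene extension and a Stille/8π–6π cascade finish.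

Key step: step 12

Remark on the chemistry: compounds 5 to 20 are carried as mixtures of the two C18 epimers, because C18 becomes trigonal in ketene 21; it is assumed that the target can be separated by HPLC from the ring diastereomer co-formed in step 26.

Step 1
Reactants: 1 methyl (R)-3-hydroxy-2-methylpropanoate; 2 benzyl 2,2,2-trichloroacetimidate
Product: 3 methyl (R)-3-(benzyloxy)-2-methylpropanoate
Conditions: CF3SO3H (cat.), CH2Cl2/cyclohexane, 0 °C → rt
Reagents that add atoms: benzyl 2,2,2-trichloroacetimidate ClC(Cl)(Cl)C(=N)OCc1ccccc1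
Why: Acid-catalysed O-benzylation with the trichloroacetimidate needs no base, so the base-sensitive β-hydroxy ester keeps its configuration (no new stereocentre).

Step 2
Reactants: 3 methyl (R)-3-(benzyloxy)-2-methylpropanoate; 4 tert-butyl propanoate
Product: 5 tert-butyl (4R)-5-(benzyloxy)-2,4-dimethyl-3-oxopentanoate (both C2 epimers)
Conditions: LiN(iPr)2 (2.6 equiv), 4 (2.5 equiv), THF, −78 °C; then 3, −78 → −30 °C; aq. NH4Cl
Reagents that add atoms: tert-butyl propanoate CCC(=O)OC(C)(C)C
Why: Crossed Claisen condensation in which the excess lithium enolate holds the product as its stabilised β-keto ester enolate, which stops a second addition and shields the C4 centre (C20) from enolisation; the new C2 centre (C18) is left unselective because it is later made trigonal.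

Step 3
Reactants: 5 tert-butyl (4R)-5-(benzyloxy)-2,4-dimethyl-3-oxopentanoate; 6 1,2-bis(trimethylsilyloxy)ethane
Product: 7 tert-butyl 2-{2-[(2R)-1-(benzyloxy)propan-2-yl]-1,3-dioxolan-2-yl}propanoate
Conditions: Me3SiOSO2CF3 (10 mol%), CH2Cl2, −78 → −20 °C; pyridine quench
Reagents that add atoms: 1,2-bis(trimethylsilyloxy)ethane C[Si](C)(C)OCCO[Si](C)(C)C
Why: Aprotic silyl-transfer ketalisation at low temperature should convert the hindered ketone without loss of the tert-butyl ester, β-elimination of the benzyloxy group or epimerisation next to the ketone.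

Step 4
Reactants: 7 tert-butyl 2-{2-[(2R)-1-(benzyloxy)propan-2-yl]-1,3-dioxolan-2-yl}propanoate
Product: 8 tert-butyl 2-{2-[(2R)-1-hydroxypropan-2-yl]-1,3-dioxolan-2-yl}propanoate
Conditions: H2 (1 atm), Pd/C (10% Pd on carbon), EtOAc, rt
Reagents that add atoms: none
Why: Hydrogenolysis of the benzyl ether is neutral and leaves the dioxolane and the tert-butyl ester untouched.

Step 5
Reactants: 8 tert-butyl 2-{2-[(2R)-1-hydroxypropan-2-yl]-1,3-dioxolan-2-yl}propanoate
Product: 9 tert-butyl 2-{2-[(2R)-1-oxopropan-2-yl]-1,3-dioxolan-2-yl}propanoate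
Conditions: Dess–Martin periodinane, NaHCO3, CH2Cl2, 0 °C → rt; used at once
Reagents that add atoms: none
Why: Buffered Dess–Martin oxidation gives the α-branched aldehyde without epimerising the adjacent centre.

Step 6
Reactants: 9 tert-butyl 2-{2-[(2R)-1-oxopropan-2-yl]-1,3-dioxolan-2-yl}propanoate; 10 methyl 2-[bis(2,2,2-trifluoroethoxy)phosphoryl]propanoate
Product: 11 methyl (2Z,4R)-4-{2-[1-(tert-butoxy)-1-oxopropan-2-yl]-1,3-dioxolan-2-yl}-2-methylpent-2-enoate
Conditions: 10 (1.2 equiv), KN(SiMe3)2 (1.15 equiv), 18-crown-6, THF, −78 °C; then 9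
Reagents that add atoms: methyl 2-[bis(2,2,2-trifluoroethoxy)phosphoryl]propanoate COC(=O)C(C)P(=O)(OCC(F)(F)F)OCC(F)(F)F
Why: Still–Gennari olefination, in which the trifluoroethyl phosphonate adds irreversibly and eliminates fast, gives the Z-trisubstituted enoate (ester cis to C4) under kinetic control, and the weakly basic phosphonate anion should not epimerise the aldehyde.

Step 7
Reactants: 11 methyl (2Z,4R)-4-{2-[1-(tert-butoxy)-1-oxopropan-2-yl]-1,3-dioxolan-2-yl}-2-methylpent-2-enoate
Product: 12 tert-butyl 2-{2-[(2R,3Z)-5-hydroxy-4-methylpent-3-en-2-yl]-1,3-dioxolan-2-yl}propanoate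
Conditions: iBu2AlH (2.2 equiv), CH2Cl2, −78 °C; aq. potassium sodium tartrate
Reagents that add atoms: none
Why: 1,2-Reduction of the conjugated methyl ester by iBu2AlH at −78 °C, where the hindered tert-butyl ester is inert, gives the Z-allylic alcohol with the geometry untouched.

Step 8
Reactants: 12 tert-butyl 2-{2-[(2R,3Z)-5-hydroxy-4-methylpent-3-en-2-yl]-1,3-dioxolan-2-yl}propanoate; 13 tert-butyl(chloro)diphenylsilane
Product: 14 tert-butyl 2-{2-[(2R,3Z)-5-[(tert-butyldiphenylsilyl)oxy]-4-methylpent-3-en-2-yl]-1,3-dioxolan-2-yl}propanoate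
Conditions: 13, imidazole, DMF, rt
Reagents that add atoms: tert-butyl(chloro)diphenylsilane CC(C)(C)[Si](Cl)(c1ccccc1)c1ccccc1
Why: Standard silylation of the primary allylic alcohol; the tert-butyldiphenylsilyl group is chosen because it survives the later acid hydrolysis of the dioxolane and keeps the hydroxyl capped during oxygen insertion.

Step 9
Reactants: 14 tert-butyl 2-{2-[(2R,3Z)-5-[(tert-butyldiphenylsilyl)oxy]-4-methylpent-3-en-2-yl]-1,3-dioxolan-2-yl}propanoate
Product: 15 2-{2-[(2R,3Z)-5-[(tert-butyldiphenylsilyl)oxy]-4-methylpent-3-en-2-yl]-1,3-dioxolan-2-yl}propan-1-ol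
Conditions: LiAlH4, Et2O, 0 °C → rt; NaOH/H2O work-up
Reagents that add atoms: none
Why: Hydride reduction of the tert-butyl ester opens a reduction–oxidation path to the C17 acid that avoids the acid otherwise needed to cleave a tert-butyl ester, so the dioxolane and the allylic silyl ether are spared.

Step 10
Reactants: 15 2-{2-[(2R,3Z)-5-[(tert-butyldiphenylsilyl)oxy]-4-methylpent-3-en-2-yl]-1,3-dioxolan-2-yl}propan-1-ol; 16 water
Product: 18 2-{2-[(2R,3Z)-5-[(tert-butyldiphenylsilyl)oxy]-4-methylpent-3-en-2-yl]-1,3-dioxolan-2-yl}propanoic acid, via aldehyde 17 (not isolated)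
Conditions: TEMPO (20 mol%), PhI(OAc)2 (2.5 equiv), MeCN/pH 7 phosphate buffer (1:1), rt
Reagents that add atoms: water O
Why: Oxoammonium (TEMPO) oxidation takes the primary alcohol through the aldehyde hydrate to the acid under buffered conditions that dioxolane, silyl ether and trisubstituted alkene tolerate.

Step 11
Reactants: 18 2-{2-[(2R,3Z)-5-[(tert-butyldiphenylsilyl)oxy]-4-methylpent-3-en-2-yl]-1,3-dioxolan-2-yl}propanoic acid; 19 1-chloro-N,N,2-trimethylprop-1-en-1-amine
Product: 20 2-{2-[(2R,3Z)-5-[(tert-butyldiphenylsilyl)oxy]-4-methylpent-3-en-2-yl]-1,3-dioxolan-2-yl}propanoyl chloride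
Conditions: 19 (1.2 equiv), CH2Cl2, 0 °C → rt; evaporation, used crude
Reagents that add atoms: 1-chloro-N,N,2-trimethylprop-1-en-1-amine CC(C)=C(Cl)N(C)C
Why: The α-chloroenamine converts the acid into its chloride under neutral conditions (the by-product is an amide, not free HCl), which protects the dioxolane and the allylic silyl ether.

Step 12
Reactants: 20 2-{2-[(2R,3Z)-5-[(tert-butyldiphenylsilyl)oxy]-4-methylpent-3-en-2-yl]-1,3-dioxolan-2-yl}propanoyl chloride
Product: 22 6-{[(tert-butyldiphenylsilyl)oxy]methyl}-1,3,6-trimethylspiro[bicyclo[2.1.1]hexane-2,2'-[1,3]dioxolan]-5-one (C6 silyloxymethyl syn to the C2–C3 bridge; C3 methyl on the side of the C5 carbonyl bridge), via ketene 21 (not isolated)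
Conditions: Et3N (5 equiv), toluene, 110 °C, slow addition of 20 (final 0.005 M)
Reagents that add atoms: none
Why: Et3N dehydrochlorinates 20 to dialkylketene 21, whose electrophilic carbon C17 bonds to the nearer alkene carbon C16 while positive charge builds on tertiary C15, and C18 then closes on C15 in an asynchronous thermal [2+2] that is suprafacial on the alkene; the closest known reaction type is the intramolecular crossed ketene–alkene cycloaddition that gives bicyclo[3.1.1]heptan-6-ones and, with two-atom tethers, bicyclo[2.1.1]hexan-5-ones. The cyclopentane (C15–C16–C20–C19–C18) closes through the tether and the cyclobutanone (C15–C16–C17–C18) through the cycloaddition itself, the fused alternative being a far more strained bicyclo[2.2.0]hexanone. C15 is fixed by the Z geometry, which is transferred so that the CH2OSi group cis to C20 lies over the C19–C20 bridge, and C16 and C18 follow from the bicyclic constraint. Their absolute sense is set by C20: allylic 1,3-strain turns the C20 hydrogen towards the cis CH2OSi group, so the ketene arm reaches the alkene face that leaves the C20 methyl on the side of the new carbonyl bridge. The step needs crossed regiochemistry and this one fold, which are secured by the trisubstituted terminus (charge at C15), the short tether, the gem-dialkoxy carbon C19 that favours folding, and high dilution with slow addition against ketene dimerisation.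

Step 13
Reactants: 22 6-{[(tert-butyldiphenylsilyl)oxy]methyl}-1,3,6-trimethylspiro[bicyclo[2.1.1]hexane-2,2'-[1,3]dioxolan]-5-one; 16 water
Product: 23 6-{[(tert-butyldiphenylsilyl)oxy]methyl}-1,3,6-trimethylbicyclo[2.1.1]hexane-2,5-dione
Conditions: TsOH·H2O (0.2 equiv), acetone/H2O (10:1), 40 °C
Reagents that add atoms: water O
Why: Acid-catalysed ketal hydrolysis that the tert-butyldiphenylsilyl ether survives; the carbon between the two carbonyls is quaternary and the C3 methyl (C20) already lies on the less crowded side, so enolisation cannot erode a stereocentre.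

Step 14
Reactants: 23 6-{[(tert-butyldiphenylsilyl)oxy]methyl}-1,3,6-trimethylbicyclo[2.1.1]hexane-2,5-dione; 24 3-chloroperoxybenzoic acid
Product: 25 7-{[(tert-butyldiphenylsilyl)oxy]methyl}-4,6,7-trimethyl-2-oxabicyclo[2.2.1]heptane-3,5-dione (C7 silyloxymethyl syn to the C5–C6 bridge; C6 methyl endo)
Conditions: 24 (1.5 equiv), NaHCO3, CH2Cl2, 0 °C → rt
Reagents that add atoms: 3-chloroperoxybenzoic acid OOC(=O)c1cccc(Cl)c1
Why: Baeyer–Villiger oxidation of the strained cyclobutanone, in which bridgehead C16 should migrate with retention because the other candidate C18 is directly attached to the C19 ketone and cannot carry the positive charge of a migrating group; the cyclopentanone is far less reactive and the bicarbonate buffer guards against ring cleavage of the 1,3-diketone.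

Step 15
Reactants: 25 7-{[(tert-butyldiphenylsilyl)oxy]methyl}-4,6,7-trimethyl-2-oxabicyclo[2.2.1]heptane-3,5-dione
Product: 26 7-(hydroxymethyl)-4,6,7-trimethyl-2-oxabicyclo[2.2.1]heptane-3,5-dione
Conditions: HF·pyridine, pyridine/THF, 0 °C → rt
Reagents that add atoms: none
Why: Desilylation with mildly acidic HF·pyridine avoids basic fluoride, which could open the β-keto lactone by retro-Claisen cleavage or epimerise C20.

Step 16
Reactants: 26 7-(hydroxymethyl)-4,6,7-trimethyl-2-oxabicyclo[2.2.1]heptane-3,5-dione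
Product: 27 4,6,7-trimethyl-3,5-dioxo-2-oxabicyclo[2.2.1]heptane-7-carbaldehyde
Conditions: Dess–Martin periodinane, NaHCO3, CH2Cl2, rt
Reagents that add atoms: none
Why: Dess–Martin oxidation of the primary alcohol gives a non-enolisable aldehyde on quaternary C15 and leaves ketone and lactone untouched.

Step 17
Reactants: 27 4,6,7-trimethyl-3,5-dioxo-2-oxabicyclo[2.2.1]heptane-7-carbaldehyde; 28 2-(triphenylphosphoranylidene)propanal
Product: 29 (2E)-2-methyl-3-(4,6,7-trimethyl-3,5-dioxo-2-oxabicyclo[2.2.1]heptan-7-yl)prop-2-enal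
Conditions: 28 (1.5 equiv), toluene, 100 °C
Reagents that add atoms: 2-(triphenylphosphoranylidene)propanal CC(C=O)=P(c1ccccc1)(c1ccccc1)c1ccccc1
Why: Wittig reaction with a stabilised formyl ylide under neutral conditions gives the E-enal directly (reversible addition, thermodynamic control), so no hydride step is needed beside ketone and lactone, which the ylide does not attack.

Step 18
Reactants: 29 (2E)-2-methyl-3-(4,6,7-trimethyl-3,5-dioxo-2-oxabicyclo[2.2.1]heptan-7-yl)prop-2-enal; 28 2-(triphenylphosphoranylidene)propanal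
Product: 30 (2E,4E)-2,4-dimethyl-5-(4,6,7-trimethyl-3,5-dioxo-2-oxabicyclo[2.2.1]heptan-7-yl)penta-2,4-dienal
Conditions: 28 (1.5 equiv), toluene, 100 °C
Reagents that add atoms: 2-(triphenylphosphoranylidene)propanal CC(C=O)=P(c1ccccc1)(c1ccccc1)c1ccccc1
Why: A second Wittig homologation of the same kind gives the E,E-dienal, which is less electrophilic than the enal and therefore resists further homologation.

Step 19
Reactants: 30 (2E,4E)-2,4-dimethyl-5-(4,6,7-trimethyl-3,5-dioxo-2-oxabicyclo[2.2.1]heptan-7-yl)penta-2,4-dienal; 31 ethyltriphenylphosphonium iodide; 32 iodine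
Product: 33 7-[(1E,3E,5Z)-6-iodo-2,4-dimethylhepta-1,3,5-trien-1-yl]-4,6,7-trimethyl-2-oxabicyclo[2.2.1]heptane-3,5-dione
Conditions: 31, n-BuLi, THF, rt; then 32, −78 °C; NaN(SiMe3)2, −20 °C; then 30, −78 → −40 °C
Reagents that add atoms: ethyltriphenylphosphonium iodide CC[P+](c1ccccc1)(c1ccccc1)c1ccccc1.[I-]; iodine II
Why: Stork–Zhao olefination, in which the α-iodo ylide adds to the aldehyde at −78 °C under kinetic control to give the Z-iodoalkene (iodine cis to the chain); the aldehyde is the most electrophilic carbonyl and is added last to a solution free of excess base, which protects the keto lactone.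

Step 20
Reactants: 34 prop-2-yn-1-ol; 35 methylmagnesium bromide; 32 iodine
Product: 37 (Z)-3-iodo-2-methylprop-2-en-1-ol, via alkenylmagnesium alkoxide 36 (not isolated)
Conditions: 35 (2.5 equiv), CuI (10 mol%), THF, 0 °C → rt; then 32, −20 °C → rt; aq. NH4Cl
Reagents that add atoms: methylmagnesium bromide C[Mg]Br; iodine II
Why: Copper-catalysed carbomagnesiation of the propargylic alkoxide is an anti addition held by a five-membered magnesium chelate, so iodinolysis with retention places iodine cis to the hydroxymethyl group.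

Step 21
Reactants: 37 (Z)-3-iodo-2-methylprop-2-en-1-ol; 38 ethyl 2-(triphenylphosphoranylidene)propanoate
Product: 40 ethyl (2E,4Z)-5-iodo-2,4-dimethylpenta-2,4-dienoate, via iodoenal 39 (not isolated)
Conditions: MnO2 (15 equiv), 38 (1.5 equiv), CH2Cl2, rt, dark
Reagents that add atoms: ethyl 2-(triphenylphosphoranylidene)propanoate CCOC(=O)C(C)=P(c1ccccc1)(c1ccccc1)c1ccccc1
Why: Tandem allylic oxidation–Wittig reaction in which the stabilised ylide traps the configurationally labile Z-iodoenal as it forms, giving the E-enoate without isomerising the Z-iodoalkene.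

Step 22
Reactants: 40 ethyl (2E,4Z)-5-iodo-2,4-dimethylpenta-2,4-dienoate
Product: 41 (2E,4Z)-5-iodo-2,4-dimethylpenta-2,4-dien-1-ol
Conditions: iBu2AlH (2.5 equiv), CH2Cl2, −78 °C; aq. potassium sodium tartrate
Reagents that add atoms: none
Why: 1,2-Reduction of the dienoate by iBu2AlH at −78 °C leaves the vinyl iodide and both alkene geometries untouched.

Step 23
Reactants: 41 (2E,4Z)-5-iodo-2,4-dimethylpenta-2,4-dien-1-ol
Product: 42 (2E,4Z)-5-iodo-2,4-dimethylpenta-2,4-dienal
Conditions: MnO2, CH2Cl2, rt, dark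
Reagents that add atoms: none
Why: MnO2 oxidises the allylic alcohol selectively and mildly to the dienal.

Step 24
Reactants: 42 (2E,4Z)-5-iodo-2,4-dimethylpenta-2,4-dienal; 43 but-2-yne
Product: 44 (2E,4R,5E,7Z)-8-iodo-3,5,7-trimethylocta-2,5,7-trien-4-ol
Conditions: 43, (C6H11)2BH (from BH3·SMe2 and cyclohexene), toluene, 0 °C → rt; ZnMe2, −78 °C; (2R)-(+)-3-exo-morpholinoisoborneol (5 mol%); then 42, −20 → 0 °C; aq. NH4Cl
Reagents that add atoms: but-2-yne CC#CC
Why: Syn hydroboration of the alkyne, boron-to-zinc exchange and amino-alcohol-catalysed alkenylzinc addition should deliver the (E)-but-2-en-2-yl group to the Re face of the aldehyde and set the 4R carbinol (the antipode of the ligand that gives (S)-1-phenylpropan-1-ol from benzaldehyde and ZnEt2 is used), while methyl transfer from zinc is slow and the vinyl iodide is inert.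

Step 25
Reactants: 44 (2E,4R,5E,7Z)-8-iodo-3,5,7-trimethylocta-2,5,7-trien-4-ol; 45 hexamethyldistannane
Product: 46 (2E,4R,5E,7Z)-3,5,7-trimethyl-8-(trimethylstannyl)octa-2,5,7-trien-4-ol
Conditions: 45 (2 equiv), Pd(PPh3)4 (5 mol%), iPr2NEt, toluene, 80 °C
Reagents that add atoms: hexamethyldistannane C[Sn](C)(C)[Sn](C)(C)C
Why: Palladium-catalysed iodine–tin exchange (oxidative addition, transmetalation with the distannane, reductive elimination) proceeds with retention of the Z geometry and tolerates the free alcohol.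

Step 26
Reactants: 33 7-[(1E,3E,5Z)-6-iodo-2,4-dimethylhepta-1,3,5-trien-1-yl]-4,6,7-trimethyl-2-oxabicyclo[2.2.1]heptane-3,5-dione; 46 (2E,4R,5E,7Z)-3,5,7-trimethyl-8-(trimethylstannyl)octa-2,5,7-trien-4-ol
Product: 49 shimalactone B, via tetraene 47 (not isolated), via cyclooctatriene 48 (not isolated)
Conditions: Pd(PPh3)4 (10 mol%), copper thiophene-2-carboxylate Cu(O2CC4H3S) (1.5 equiv), DMF, 0 °C → rt, dark; then 50 °C; preparative HPLC
Reagents that add atoms: none
Why: Stille coupling with retention at both Z termini gives the (5E,7Z,9Z,11E)-tetraene, which closes thermally by 8π conrotation (C5–C12 bond, C4 and C13 arms trans) and then by 6π disrotation (C6–C11 bond, cis fusion) in the mode that turns the cyclohexadiene ring away from the branched C4 arm; the sense of the conrotatory twist is biased only by the neighbouring C4 carbinol, so the diastereomer with the mirror-image bicyclo[4.2.0]octadiene is expected as a co-product and is removed by HPLC.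

Compound list
1 | methyl (R)-3-hydroxy-2-methylpropanoate | COC(=O)[C@H](C)CO | starting material
2 | benzyl 2,2,2-trichloroacetimidate | ClC(Cl)(Cl)C(=N)OCc1ccccc1 | starting material
3 | methyl (R)-3-(benzyloxy)-2-methylpropanoate | COC(=O)[C@H](C)COCc1ccccc1 | intermediate
4 | tert-butyl propanoate | CCC(=O)OC(C)(C)C | starting material
5 | tert-butyl (2RS,4R)-5-(benzyloxy)-2,4-dimethyl-3-oxopentanoate | CC(C(=O)OC(C)(C)C)C(=O)[C@H](C)COCc1ccccc1 | intermediate
6 | 1,2-bis(trimethylsilyloxy)ethane | C[Si](C)(C)OCCO[Si](C)(C)C | starting material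
7 | tert-butyl 2-{2-[(2R)-1-(benzyloxy)propan-2-yl]-1,3-dioxolan-2-yl}propanoate | CC(C(=O)OC(C)(C)C)C1(OCCO1)[C@H](C)COCc1ccccc1 | intermediate
8 | tert-butyl 2-{2-[(2R)-1-hydroxypropan-2-yl]-1,3-dioxolan-2-yl}propanoate | CC(C(=O)OC(C)(C)C)C1(OCCO1)[C@H](C)CO | intermediate
9 | tert-butyl 2-{2-[(2R)-1-oxopropan-2-yl]-1,3-dioxolan-2-yl}propanoate | CC(C(=O)OC(C)(C)C)C1(OCCO1)[C@H](C)C=O | intermediate
10 | methyl 2-[bis(2,2,2-trifluoroethoxy)phosphoryl]propanoate | COC(=O)C(C)P(=O)(OCC(F)(F)F)OCC(F)(F)F | starting material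
11 | methyl (2Z,4R)-4-{2-[1-(tert-butoxy)-1-oxopropan-2-yl]-1,3-dioxolan-2-yl}-2-methylpent-2-enoate | CC(C(=O)OC(C)(C)C)C1(OCCO1)[C@H](C)/C=C(/C)C(=O)OC | intermediate
12 | tert-butyl 2-{2-[(2R,3Z)-5-hydroxy-4-methylpent-3-en-2-yl]-1,3-dioxolan-2-yl}propanoate | CC(C(=O)OC(C)(C)C)C1(OCCO1)[C@H](C)/C=C(/C)CO | intermediate
13 | tert-butyl(chloro)diphenylsilane | CC(C)(C)[Si](Cl)(c1ccccc1)c1ccccc1 | starting material
14 | tert-butyl 2-{2-[(2R,3Z)-5-[(tert-butyldiphenylsilyl)oxy]-4-methylpent-3-en-2-yl]-1,3-dioxolan-2-yl}propanoate | CC(C(=O)OC(C)(C)C)C1(OCCO1)[C@H](C)/C=C(/C)CO[Si](c1ccccc1)(c1ccccc1)C(C)(C)C | intermediate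
15 | 2-{2-[(2R,3Z)-5-[(tert-butyldiphenylsilyl)oxy]-4-methylpent-3-en-2-yl]-1,3-dioxolan-2-yl}propan-1-ol | CC(CO)C1(OCCO1)[C@H](C)/C=C(/C)CO[Si](c1ccccc1)(c1ccccc1)C(C)(C)C | intermediate
16 | water | O | starting material
17 | 2-{2-[(2R,3Z)-5-[(tert-butyldiphenylsilyl)oxy]-4-methylpent-3-en-2-yl]-1,3-dioxolan-2-yl}propanal | CC(C=O)C1(OCCO1)[C@H](C)/C=C(/C)CO[Si](c1ccccc1)(c1ccccc1)C(C)(C)C | intermediate (not isolated)
18 | 2-{2-[(2R,3Z)-5-[(tert-butyldiphenylsilyl)oxy]-4-methylpent-3-en-2-yl]-1,3-dioxolan-2-yl}propanoic acid | CC(C(=O)O)C1(OCCO1)[C@H](C)/C=C(/C)CO[Si](c1ccccc1)(c1ccccc1)C(C)(C)C | intermediate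
19 | 1-chloro-N,N,2-trimethylprop-1-en-1-amine | CC(C)=C(Cl)N(C)C | starting material
20 | 2-{2-[(2R,3Z)-5-[(tert-butyldiphenylsilyl)oxy]-4-methylpent-3-en-2-yl]-1,3-dioxolan-2-yl}propanoyl chloride | CC(C(=O)Cl)C1(OCCO1)[C@H](C)/C=C(/C)CO[Si](c1ccccc1)(c1ccccc1)C(C)(C)C | intermediate
21 | 2-{2-[(2R,3Z)-5-[(tert-butyldiphenylsilyl)oxy]-4-methylpent-3-en-2-yl]-1,3-dioxolan-2-yl}prop-1-en-1-one (ketene) | CC(=C=O)C1(OCCO1)[C@H](C)/C=C(/C)CO[Si](c1ccccc1)(c1ccccc1)C(C)(C)C | intermediate (not isolated)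
22 | 6-{[(tert-butyldiphenylsilyl)oxy]methyl}-1,3,6-trimethylspiro[bicyclo[2.1.1]hexane-2,2'-[1,3]dioxolan]-5-one | CC(C)(C)[Si](c1ccccc1)(c1ccccc1)OC[C@]1(C)[C@H]2C(=O)[C@]1(C)C3(OCCO3)[C@@H]2C | intermediate
23 | 6-{[(tert-butyldiphenylsilyl)oxy]methyl}-1,3,6-trimethylbicyclo[2.1.1]hexane-2,5-dione | CC(C)(C)[Si](c1ccccc1)(c1ccccc1)OC[C@]1(C)[C@H]2C(=O)[C@]1(C)C(=O)[C@@H]2C | intermediate
24 | 3-chloroperoxybenzoic acid | OOC(=O)c1cccc(Cl)c1 | starting material
25 | 7-{[(tert-butyldiphenylsilyl)oxy]methyl}-4,6,7-trimethyl-2-oxabicyclo[2.2.1]heptane-3,5-dione | CC(C)(C)[Si](c1ccccc1)(c1ccccc1)OC[C@]1(C)[C@H]2OC(=O)[C@]1(C)C(=O)[C@@H]2C | intermediate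
26 | 7-(hydroxymethyl)-4,6,7-trimethyl-2-oxabicyclo[2.2.1]heptane-3,5-dione | OC[C@]1(C)[C@H]2OC(=O)[C@]1(C)C(=O)[C@@H]2C | intermediate
27 | 4,6,7-trimethyl-3,5-dioxo-2-oxabicyclo[2.2.1]heptane-7-carbaldehyde | O=C[C@]1(C)[C@H]2OC(=O)[C@]1(C)C(=O)[C@@H]2C | intermediate
28 | 2-(triphenylphosphoranylidene)propanal | CC(C=O)=P(c1ccccc1)(c1ccccc1)c1ccccc1 | starting material
29 | (2E)-2-methyl-3-(4,6,7-trimethyl-3,5-dioxo-2-oxabicyclo[2.2.1]heptan-7-yl)prop-2-enal | O=C/C(C)=C/[C@]1(C)[C@H]2OC(=O)[C@]1(C)C(=O)[C@@H]2C | intermediate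
30 | (2E,4E)-2,4-dimethyl-5-(4,6,7-trimethyl-3,5-dioxo-2-oxabicyclo[2.2.1]heptan-7-yl)penta-2,4-dienal | O=C/C(C)=C/C(C)=C/[C@]1(C)[C@H]2OC(=O)[C@]1(C)C(=O)[C@@H]2C | intermediate
31 | ethyltriphenylphosphonium iodide | CC[P+](c1ccccc1)(c1ccccc1)c1ccccc1.[I-] | starting material
32 | iodine | II | starting material
33 | 7-[(1E,3E,5Z)-6-iodo-2,4-dimethylhepta-1,3,5-trien-1-yl]-4,6,7-trimethyl-2-oxabicyclo[2.2.1]heptane-3,5-dione | C/C(I)=C/C(C)=C/C(C)=C/[C@]1(C)[C@H]2OC(=O)[C@]1(C)C(=O)[C@@H]2C | intermediate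
34 | prop-2-yn-1-ol | C#CCO | starting material
35 | methylmagnesium bromide | C[Mg]Br | starting material
36 | bromomagnesium (Z)-3-(bromomagnesio)-2-methylprop-2-en-1-olate | Br[Mg]/C=C(C)\CO[Mg]Br | intermediate (not isolated)
37 | (Z)-3-iodo-2-methylprop-2-en-1-ol | OC/C(C)=C\I | intermediate
38 | ethyl 2-(triphenylphosphoranylidene)propanoate | CCOC(=O)C(C)=P(c1ccccc1)(c1ccccc1)c1ccccc1 | starting material
39 | (Z)-3-iodo-2-methylprop-2-enal | O=C/C(C)=C\I | intermediate (not isolated)
40 | ethyl (2E,4Z)-5-iodo-2,4-dimethylpenta-2,4-dienoate | CCOC(=O)/C(C)=C/C(C)=C\I | intermediate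
41 | (2E,4Z)-5-iodo-2,4-dimethylpenta-2,4-dien-1-ol | OC/C(C)=C/C(C)=C\I | intermediate
42 | (2E,4Z)-5-iodo-2,4-dimethylpenta-2,4-dienal | O=C/C(C)=C/C(C)=C\I | intermediate
43 | but-2-yne | CC#CC | starting material
44 | (2E,4R,5E,7Z)-8-iodo-3,5,7-trimethylocta-2,5,7-trien-4-ol | C/C=C(\C)[C@@H](O)/C(C)=C/C(C)=C\I | intermediate
45 | hexamethyldistannane | C[Sn](C)(C)[Sn](C)(C)C | starting material
46 | (2E,4R,5E,7Z)-3,5,7-trimethyl-8-(trimethylstannyl)octa-2,5,7-trien-4-ol | C/C=C(\C)[C@@H](O)/C(C)=C/C(C)=C\[Sn](C)(C)C | intermediate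
47 | (2E,4R,5E,7Z,9Z,11E,13E)-tetradecaheptaenol carrying the oxabicycle at C14 (open-chain tetraene C5=C6–C7=C8–C9=C10–C11=C12) | C/C=C(\C)[C@@H](O)/C(C)=C/C(C)=C\C(C)=C/C(C)=C/C(C)=C/[C@]1(C)[C@H]2OC(=O)[C@]1(C)C(=O)[C@@H]2C | intermediate (not isolated)
48 | cycloocta-2,4,6-triene C5–C12 with the C4 carbinol arm and the C13 alkenyl arm trans | C/C=C(\C)[C@@H](O)[C@@]1(C)/C=C(C)\C=C(C)/C=C(C)\[C@@H]1/C(C)=C/[C@]1(C)[C@H]2OC(=O)[C@]1(C)C(=O)[C@@H]2C | intermediate (not isolated)
49 | shimalactone B | C/C=C(\C)[C@@H](O)[C@@]1(C)[C@@H]2C(C)=CC(C)=C[C@]2(C)[C@@H]1/C(C)=C/[C@]1(C)[C@H]2OC(=O)[C@]1(C)C(=O)[C@@H]2C | target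

Total step count: 26. Longest linear sequence: 20 steps (steps 1–19 and 26).

Steps most likely to fail

Step 12. The hindered dialkylketene may be consumed by dimerisation or other intermolecular pathways before it folds onto the alkene, and the fold selection by C20 may be incomplete. The fallback sets out from 20 and returns at 22. Acid chloride 20 is treated with dimethylamine and Et3N in CH2Cl2 to give 2-{2-[(2R,3Z)-5-[(tert-butyldiphenylsilyl)oxy]-4-methylpent-3-en-2-yl]-1,3-dioxolan-2-yl}-N,N-dimethylpropanamide F1. Activation with (CF3SO2)2O and 2,6-di-tert-butyl-4-methylpyridine in ClCH2CH2Cl at 80 °C generates the far more electrophilic keteniminium ion, which should undergo the same crossed intramolecular [2+2] (keteniminium–alkene cycloaddition) to the bicyclic N,N-dimethyliminium triflate F2. Aqueous NaHCO3 hydrolyses F2 to ketone 22.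

Step 14. The strained 1,3-diketone may be opened by retro-Claisen cleavage of the peracid adduct before migration occurs. The fallback sets out from 22 and returns at 25, and avoids the diketone altogether. Ketal 22 is oxidised with CF3CO3H (from (CF3CO)2O and urea·H2O2) buffered with Na2HPO4 in CH2Cl2 at 0 °C to the dioxolane-protected lactone 7-{[(tert-butyldiphenylsilyl)oxy]methyl}-4,6,7-trimethylspiro[2-oxabicyclo[2.2.1]heptane-5,2'-[1,3]dioxolan]-3-one F3. Migration of C16 then relies on the weaker inductive deactivation of C18 by the two ketal oxygens under this more electron-demanding peracid, and a regioisomer may have to be separated. Hydrolysis with TsOH·H2O in aqueous acetone gives 25.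

Step 26. Facial control over the conrotatory twist may be poor and could leave the target as the minor ring diastereomer. The fallback sets out from 42 and returns at 49. It uses the epimeric carbinol, which should reverse the preferred twist relative to the remote oxabicycle, and corrects C4 afterwards. Step 24 is run with the enantiomeric ligand (2S)-(−)-3-exo-morpholinoisoborneol to give (2E,4S,5E,7Z)-8-iodo-3,5,7-trimethylocta-2,5,7-trien-4-ol F4, which is stannylated as in step 25 to (2E,4S,5E,7Z)-3,5,7-trimethyl-8-(trimethylstannyl)octa-2,5,7-trien-4-ol F5. Coupling of F5 with 33 as in step 26 gives 4-epi-shimalactone B F6, which has the ring configuration of the target. Dess–Martin oxidation gives the C4 ketone 4-dehydroshimalactone B F7. A Corey–Bakshi–Shibata reduction with catecholborane in toluene at −78 °C, using the oxazaborolidine enantiomer that delivers hydride to the face giving the 4R alcohol (the (S)-catalyst if quaternary C5 acts as the large group), returns 49. The C19 ketone, which is flanked by a quaternary and a tertiary carbon inside the bicycle, should react much more slowly than the enone.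

Further compounds
F1 | step 12 | 2-{2-[(2R,3Z)-5-[(tert-butyldiphenylsilyl)oxy]-4-methylpent-3-en-2-yl]-1,3-dioxolan-2-yl}-N,N-dimethylpropanamide | CN(C)C(=O)C(C)C1(OCCO1)[C@H](C)/C=C(/C)CO[Si](c1ccccc1)(c1ccccc1)C(C)(C)C
F2 | step 12 | N-[6-{[(tert-butyldiphenylsilyl)oxy]methyl}-1,3,6-trimethylspiro[bicyclo[2.1.1]hexane-2,2'-[1,3]dioxolan]-5-ylidene]-N-methylmethanaminium trifluoromethanesulfonate | CC(C)(C)[Si](c1ccccc1)(c1ccccc1)OC[C@]1(C)[C@H]2C(=[N+](C)C)[C@]1(C)C3(OCCO3)[C@@H]2C.[O-]S(=O)(=O)C(F)(F)F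
F3 | step 14 | 7-{[(tert-butyldiphenylsilyl)oxy]methyl}-4,6,7-trimethylspiro[2-oxabicyclo[2.2.1]heptane-5,2'-[1,3]dioxolan]-3-one | CC(C)(C)[Si](c1ccccc1)(c1ccccc1)OC[C@]1(C)[C@H]2OC(=O)[C@]1(C)C3(OCCO3)[C@@H]2C
F4 | step 26 | (2E,4S,5E,7Z)-8-iodo-3,5,7-trimethylocta-2,5,7-trien-4-ol | C/C=C(\C)[C@H](O)/C(C)=C/C(C)=C\I
F5 | step 26 | (2E,4S,5E,7Z)-3,5,7-trimethyl-8-(trimethylstannyl)octa-2,5,7-trien-4-ol | C/C=C(\C)[C@H](O)/C(C)=C/C(C)=C\[Sn](C)(C)C
F6 | step 26 | 4-epi-shimalactone B | C/C=C(\C)[C@H](O)[C@@]1(C)[C@@H]2C(C)=CC(C)=C[C@]2(C)[C@@H]1/C(C)=C/[C@]1(C)[C@H]2OC(=O)[C@]1(C)C(=O)[C@@H]2C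
F7 | step 26 | 4-dehydroshimalactone B (C4 ketone) | C/C=C(\C)C(=O)[C@@]1(C)[C@@H]2C(C)=CC(C)=C[C@]2(C)[C@@H]1/C(C)=C/[C@]1(C)[C@H]2OC(=O)[C@]1(C)C(=O)[C@@H]2C
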